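All runs come from a simulation with constants of no real substance.

Size the partner charge by what the side-product branch takes, before spending material on the next flask.

| flask | substrate | partner | remark | time |
|---|---|---|---|---|
| alder | 0.16 M | 0.19 M (fed, over 10 min) | run made earlier |  |
| elm | 0.16 M | 0.32 M (fed, over 10 min) | run made earlier |  |
| birch | 0.16 M | 0.43 M (fed, over 10 min) | run made earlier |  |
| eta | 0.16 M | 0.150 M (fed, over 10 min) |  | 80 min |
| theta | 0.16 M | 0.300 M (fed, over 10 min) |  | 80 min |
| epsilon | 0.16 M | 0.600 M (fed, over 10 min) |  | 80 min |

| run | time / min | target / % | side product / % |
|---|---|---|---|
| alder | 8.00 | 1 | 13 |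
| alder | 20.0 | 7 | 31 |
| alder | 40.0 | 9 | 41 |
| alder | 60.0 | 14 | 39 |
| elm | 8.00 | 0 | 21 |
| elm | 20.0 | 8 | 49 |
| elm | 40.0 | 19 | 52 |
| elm | 60.0 | 24 | 53 |
| birch | 8.00 | 2 | 26 |
| birch | 20.0 | 11 | 53 |
| birch | 40.0 | 25 | 58 |
| birch | 60.0 | 30 | 59 |

(scatter of a reading: 1.5 percentage points)

- "hardly changes" means that all values lie within two and a half points (for a concentration: within two and a half percent of the largest)

- share of target in all that became target or side product for eta, theta, epsilon, in this order
- how that number moves from the first to the last of them (hardly changes / rises all the way / falls all the way / rises, then falls / falls, then rises)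

I start from the end state. In the alder, elm and birch runs the side product hardly changes between the last two readings, so its last value tells how much substrate took that branch for good. Dividing side product by the remainder gives odds, and dividing the odds by the partner charge gives 3.36 /M for alder, 3.52 /M for elm and 3.35 /M for birch. Their mean, 3.41 /M, is my branching constant, a selectivity factor per molar of partner charged.

If everything outside the side product ended as target, the share would reach a ceiling of one over one plus the constant times the charge. That ceiling is 66.1% for eta, 49.4% for theta and 32.8% for epsilon, so it falls as partner rises.

The approach to it runs the other way. The part that is neither product at the last reading is 47.0% in alder, against 11.0% in birch. Alder's share there, 26.4%, is my figure for eta. Elm gained 5 percentage points of target between its last two readings, and one more such step gives it a share of 35.4%, my figure for theta, which is higher than epsilon's ceiling, but that gap of 2.6 points rests on readings with a scatter of 1.5 points, so the fall is the weaker part of my reckoning. So I expect a rise and then a fall, and I charge 0.300 M next: twice that partner buys a lower ceiling.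

The forecast gives 27%, 33% and 38%, a row that rises all the way, as “a modest, saturating rise”.

The flasks give 26.4%, 35.6% and 31.5%: the row rises, then falls.

    partner + intermediate C → target (k = 0.430 /M/min)
    substrate → decomposition product (k = 2.20 × 10⁻⁵ /min)
    substrate → intermediate A (k = 0.870 /min)
    partner + intermediate B ⇌ intermediate C (K = 4.40 /M, k = 0.350 /M/min)
    intermediate A → intermediate B (k = 0.0470 /min)
    intermediate C → decomposed reagent (k = 0.0210 /min)
    partner + intermediate A → side product (k = 0.310 /M/min)

Epsilon stands just under its ceiling of 32.8%, and reading it ten times later makes no real difference, so this flask has reached its end state. Feeding the partner bit by bit is one part of what holds epsilon's share up: the same charge added at once gives 20.7% against 31.5%. Eta stays far below its ceiling of 66.1%, with intermediate B still holding 40.0% of the substrate at 80.0 min. The early reading is part of that gap: ten times later eta's share is 34.0%, and decomposed reagent by then stands at 24.7% of the substrate.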